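- In a one-step world, where reagent meets starting material and no product reacts further, the surviving fraction of the charge is exp(−N), with N the turnovers each molecule has had. This flask has further steps in series, and the reagent is fed.

| flask | solid substrate | reagent | time | remark |
|---|---|---|---|---|
| red | 0.061 M | 0.0400 M (fed, over 2.0 h) | 4.0 h | the fed solution adds 1.0 times the starting volume |
| amber | 0.061 M | 0.0800 M (fed, over 2.0 h) | 4.0 h | the fed solution adds 1.0 times the starting volume |
| grey | 0.061 M | 0.150 M (fed, over 2.0 h) | 4.0 h | the fed solution adds 1.0 times the starting volume |
| violet | 0.061 M | 0.300 M (fed, over 2.0 h) | 4.0 h | the fed solution adds 1.0 times the starting volume |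
| green | 0.061 M | 0.600 M (fed, over 2.0 h) | 4.0 h | the fed solution adds 1.0 times the starting volume |

    starting material + reagent → mono adduct (k1 = 0.00205 M⁻¹ s⁻¹)
    reagent + mono adduct → bis adduct (k2 = 0.00237 M⁻¹ s⁻¹)
    reagent + bis adduct → tris adduct (k3 = 0.00569 M⁻¹ s⁻¹)
    solid substrate ⇌ starting material, rate k4*(cs4 - [starting material]) while solid is left; crystals form when [starting material] > cs4 (cs4 = 44 mM, k4 = 7.94 × 10⁻⁴ s⁻¹)

- charges are per starting volume, the dose included; the dosed solution carries all of it
- given per volume of solution although it is solid: solid substrate
- at the start none of the solid substrate is in solution
- "hardly changes" means that all values lie within two and a half points (for a concentration: within two and a half percent of the largest)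
- run time (red): 4.0 h

1. [mono adduct] at the end for red, amber, grey, violet, green, in this order
2. how the row runs (rises all the way / falls all the way / hardly changes / rises, then falls / falls, then rises)

- The time constant of the dissolving, 21.0 min, is shorter than the feed, so as an estimate I start counting at time zero.
- If none of the reagent were used, its concentration would climb to half its charge while the volume doubles, and then stay there. The rate constant of the first step times this concentration, summed over the run, gives for red the turnover count 0.476, a pseudo-first-order count that treats the fed reagent as free.
- The count grows with the charge: 0.953 for amber, 1.79 for grey, 3.57 for violet and 7.15 for green.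
- The second constant is close to the first, so I take the mono adduct fraction as N exp(−N). That gives 29.6%, 36.7%, 29.9%, 10.1% and 0.561%, with the top at amber.
- One number falls short in red: losing 37.9% of the starting material would use 57.8% of the reagent charge, so the free reagent is overcounted and I expect the real count to be lower.
- The forecast gives 0.0072 M, 0.0099 M, 0.0098 M, 0.005 M and 4.000 × 10⁻⁴ M, a row that rises, then falls, holding that “Mono adduct peaks near 0.33 of the substrate around the amber-to-grey charges”.
- The flask gives 0.00697 M, 0.00980 M, 0.0100 M, 0.00538 M and 5.34 × 10⁻⁴ M, a row that rises, then falls. As fractions of the charge these are 22.8%, 32.1%, 32.9%, 17.6% and 1.75%, and grey stands highest in the row, not amber as I reckoned.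
- In red, the half-life of mono adduct by the second step, 14 h at 0.347 h, is longer than the run of 4.0 h, and the 72.3% of starting material left at the end reads as 0.324 turnovers against my count of 0.476. In grey, the 30.3% left reads as 1.19 turnovers against my 1.79, a ratio of 0.667 beside 0.681 in red.

Its constants come from no measurement; what happens was integrated by code.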